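The route cuts C4a–C8a and C5–C6 of the cis-fused decahydroquinoline. In carbocycle B the neighbours C8a, C4a and C5 hold N1, C4 and C1′ on one face. This cis,cis triad is what an (E)-1-amidodiene and a (Z)-alkene leave when they combine endo. One intramolecular Diels–Alder reaction therefore closes piperidine ring A and cyclohexene ring B together and sets C4a, C5 and C8a. The precursor is a methyl (Z)-5-benzyloxy-6-(N-butadienylamino)hept-2-enoate. Its carbamate carbonyl is tied to an oxygen on C9 (the future C2 methyl) as an oxazolidinone. The tie keeps C9 equatorial and C8 axial, which secures the C2/C8a-trans face. C9 is deoxygenated afterwards.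

Key step: step 8

Assumption: labels follow decahydroquinoline numbering (N1–C8a), the C5 chain is C1′–C8′ and C9 is the carbon on C2. An open-chain N-alkoxycarbonyl group is taken to push the C2 substituent axial (allylic 1,3-strain), which would favour the unwanted C2/C8a-cis adduct, hence the cyclic carbamate.

Step 1
Reactants: 1 N-Boc-D-serinal acetonide
Product: 3 tert-butyl (4R)-4-[(1R)-1-hydroxybut-3-en-1-yl]-2,2-dimethyl-1,3-oxazolidine-3-carboxylate (syn), via borinate ester 2 (not isolated)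
Conditions: (+)-Ipc2B(allyl) (Ipc groups from (−)-α-pinene), Et2O, −78 °C; then NaOH, H2O2, 0 °C to rt
Reagents that add atoms: B-allylbis(isopinocampheyl)borane, C=CCB([C@H]1C[C@H]2C[C@@H]([C@@H]1C)C2(C)C)[C@H]1C[C@H]2C[C@@H]([C@@H]1C)C2(C)C
Why: Brown allylboration: the two isopinocampheyl groups steer the closed chair (Zimmerman–Traxler) transition state to the aldehyde face that sets C3 as (R), the syn N/O pair, against the Felkin–Anh (anti) bias of the substrate, while −78 °C keeps C2 intact.

Step 2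
Reactants: 3 syn homoallylic alcohol
Product: 4 tert-butyl (4R)-4-[(1R)-1-(benzyloxy)but-3-en-1-yl]-2,2-dimethyl-1,3-oxazolidine-3-carboxylate
Conditions: NaH, BnBr, Bu4NI (cat.), THF, 0 °C to rt
Reagents that add atoms: benzyl bromide, BrCc1ccccc1
Why: Williamson etherification of the sodium alkoxide; the nitrogen is fully substituted, so only O3 can be benzylated, and the ether falls in the later hydrogenation.

Step 3
Reactants: 4 benzyl ether
Product: 6 tert-butyl (4R)-4-[(1R)-1-(benzyloxy)-3-oxopropyl]-2,2-dimethyl-1,3-oxazolidine-3-carboxylate, via secondary ozonide 5 (not isolated)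
Conditions: O3, CH2Cl2, −78 °C (indicator end point); Me2S, −78 °C to rt
Reagents that add atoms: ozone, [O-][O+]=O
Why: Ozonolysis with reductive work-up cleaves the only alkene to the C4a aldehyde; because N1 still carries Boc and the acetonide carbon, the γ-amino aldehyde cannot close to a cyclic hemiaminal.

Step 4
Reactants: 6 aldehyde
Product: 7 tert-butyl (4R)-4-[(1R,3Z)-1-(benzyloxy)-5-methoxy-5-oxopent-3-en-1-yl]-2,2-dimethyl-1,3-oxazolidine-3-carboxylate
Conditions: (CF3CH2O)2P(O)CH2CO2Me, KN(SiMe3)2, 18-crown-6, THF, −78 °C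
Reagents that add atoms: methyl bis(2,2,2-trifluoroethyl)phosphonoacetate, COC(=O)CP(=O)(OCC(F)(F)F)OCC(F)(F)F
Why: Still–Gennari variant of the Horner–Wadsworth–Emmons olefination: the electron-poor phosphonate and the dissociated potassium ion make elimination fast and kinetically (Z)-selective, which fixes the C4a=C5 geometry, and the blocked nitrogen excludes 5-exo aza-Michael addition.

Step 5
Reactants: 7 (Z)-enoate acetonide
Product: 8 methyl (2Z,5R,6R)-5-(benzyloxy)-6-[(tert-butoxycarbonyl)amino]-7-hydroxyhept-2-enoate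
Conditions: TsOH·H2O (cat.), MeOH, rt
Reagents that add atoms: none
Why: Acid-catalysed transacetalisation removes the N,O-isopropylidene group under conditions that leave Boc, the benzyl ether and the (Z)-enoate alone.

Step 6
Reactants: 8 N-Boc amino alcohol
Product: 10 methyl (2Z,5R)-5-(benzyloxy)-5-[(4R)-2-oxo-1,3-oxazolidin-4-yl]pent-2-enoate, via primary mesylate 9 (not isolated)
Conditions: MsCl, iPr2NEt, ClCH2CH2Cl, 0 °C, then 80 °C
Reagents that add atoms: none
Why: Neighbouring-group participation: the Boc carbonyl oxygen displaces the primary mesylate (5-exo-tet) and the tert-butyl group leaves as isobutene, so the oxazolidinone tying the carbamate to C9 forms without a free amine or strong base that could add to the enoate.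

Step 7
Reactants: 10 N–H oxazolidinone; 11 crotonaldehyde
Product: 13 methyl (2Z,5R)-5-(benzyloxy)-5-[(4R)-3-[(1E)-buta-1,3-dien-1-yl]-2-oxo-1,3-oxazolidin-4-yl]pent-2-enoate, via hemiaminal 12 (not isolated)
Conditions: TsOH·H2O (cat.), BHT, 4 Å molecular sieves, toluene, 80 °C
Reagents that add atoms: none
Why: Acid-catalysed condensation of a cyclic carbamate N–H with an enolisable enal (hemiaminal, N-acyliminium ion, loss of the γ-proton), the known route to N-dienyl lactams, which gives the conjugated (E)-dienamide as the thermodynamic isomer.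

Step 8
Reactants: 13 N-dienyl oxazolidinone (Z)-enoate
Product: 14 methyl (2R,3R,4aS,5S,8aR)-3-(benzyloxy)-2-(hydroxymethyl)-1,2,3,4,4a,5,6,8a-octahydroquinoline-5-carboxylate N1,O-cyclic carbamate (cis-fused, C7=C8)
Conditions: toluene (0.01 M), BHT (cat.), sealed tube, 130 °C
Reagents that add atoms: none
Why: Concerted, asynchronous, suprafacial [4+2] cycloaddition of the electron-rich (E)-1-amidodiene C8a=C8–C7=C6 with the electron-poor C4a=C5, the known intramolecular Diels–Alder reaction of N-acyl-N-dienylamines that gives cis-fused hydroquinolines. Ring B (cyclohexene) closes by the cycloaddition itself, and ring A (piperidine) closes because the four-atom tether N1–C2–C3–C4 folds into a chair as C4a meets C8a (terminally tethered, type 1 mode); the tether also enforces the regiochemistry, which is the electronically less favoured 1,3-placement of N and ester. The (Z)-geometry is carried over suprafacially and puts C4 and C1′ cis on C4a and C5, and the endo arrangement puts N1 cis to C4, which gives the cis fusion; in it the tether and ester lie under the diene, helped by secondary overlap of the ester carbonyl and by the preferred rotamer with the carbamate C=O beside H8a and C8 beside C2. The face is fixed by C2: C9 lies in the flat oxazolidinone plane and is therefore equatorial in the forming chair, and C3 leaves that plane on one side only, so the enoate reaches one diene face and gives C8, H2 and O3 axial, hence (4aS,5S,8aR) with C2/C8a trans. The step needs endo and facial selectivity; both rest on the rigid N-dienyl oxazolidinone, whose other rotamer would require a boat tether or give a trans-fused adduct with C8 pressed against the carbonyl oxygen.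

Step 9
Reactants: 14 tricyclic ester
Product: 15 (2R,3R,4aS,5S,8aR)-3-(benzyloxy)-2,5-bis(hydroxymethyl)-1,2,3,4,4a,5,6,8a-octahydroquinoline N1,O(C9)-cyclic carbamate
Conditions: LiBH4, THF, 0 °C to rt
Reagents that add atoms: none
Why: Chemoselective ester reduction with LiBH4, which leaves the cyclic carbamate, the alkene and the benzyl ether untouched.

Step 10
Reactants: 15 primary alcohol
Product: 16 (2R,3R,4aS,5S,8aR)-3-(benzyloxy)-2-(hydroxymethyl)-1,2,3,4,4a,5,6,8a-octahydroquinoline-5-carbaldehyde N1,O-cyclic carbamate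
Conditions: Dess–Martin periodinane, CH2Cl2, 0 °C to rt
Reagents that add atoms: none
Why: Dess–Martin oxidation under non-enolising conditions stops at the aldehyde and should not disturb C5.

Step 11
Reactants: 17 (R)-2-propyloxirane
Product: 18 (R)-hept-1-en-4-ol
Conditions: CH2=CHMgBr, CuI (cat.), THF, −30 to 0 °C; then H2O
Reagents that add atoms: vinylmagnesium bromide, C=C[Mg]Br
Why: Copper-catalysed Grignard opening of a terminal epoxide (SN2 at the CH2 terminus), so the C–O stereocentre C5′ is retained as (R).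

Step 12
Reactants: 18 (R)-hept-1-en-4-ol
Product: 19 (R)-tert-butyl(hept-1-en-4-yloxy)dimethylsilane
Conditions: TBSCl, imidazole, DMF, rt
Reagents that add atoms: tert-butyldimethylsilyl chloride, CC(C)(C)[Si](C)(C)Cl
Why: Imidazole-promoted silylation protects O5′ as an ether that survives base, hydride and hydrogenation and falls to acid at the end.

Step 13
Reactants: 19 silyl ether
Product: 21 (R)-4-(tert-butyldimethylsilyloxy)heptan-1-ol, via B-alkyl-9-BBN adduct 20 (not isolated)
Conditions: 9-BBN, THF, 0 °C to rt; then NaOH, H2O2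
Reagents that add atoms: hydrogen peroxide, OO
Why: Hydroboration–oxidation: bulky 9-BBN adds anti-Markovnikov to the terminal alkene, and oxidation with retention gives the primary alcohol at C2′.

Step 14
Reactants: 21 primary alcohol
Product: 22 (R)-tert-butyl[(1-iodoheptan-4-yl)oxy]dimethylsilane
Conditions: I2, PPh3, imidazole, CH2Cl2, 0 °C to rt
Reagents that add atoms: iodine, II
Why: Appel-type iodination (SN2 on the alkoxyphosphonium ion) converts the primary alcohol and leaves the silyl ether in place.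

Step 15
Reactants: 22 primary iodide
Product: 23 [(4R)-4-(tert-butyldimethylsilyloxy)heptyl]triphenylphosphonium iodide
Conditions: PPh3, MeCN, reflux
Reagents that add atoms: triphenylphosphine, c1ccccc1P(c1ccccc1)c1ccccc1
Why: SN2 quaternisation of PPh3 by the primary iodide gives the Wittig salt carrying C2′–C8′.

Step 16
Reactants: 23 phosphonium iodide; 16 aldehyde
Product: 25 (2R,3R,4aS,5R,8aR)-3-(benzyloxy)-5-[(1Z,5R)-5-(tert-butyldimethylsilyloxy)oct-1-en-1-yl]-2-(hydroxymethyl)-1,2,3,4,4a,5,6,8a-octahydroquinoline N1,O-cyclic carbamate (C5 spatially unchanged), via phosphorus ylide 24 (not isolated)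
Conditions: NaN(SiMe3)2, THF, −78 to 0 °C; then 16, −78 °C to rt
Reagents that add atoms: none
Why: Wittig olefination with the non-stabilised ylide forms C1′=C2′; addition at −78 °C is faster than enolisation of the aldehyde, so C5 is kept, and the alkene geometry is irrelevant because it is hydrogenated later.

Step 17
Reactants: 25 oxazolidinone
Product: 26 [(2R,3R,4aS,5R,8aR)-3-(benzyloxy)-5-[(1Z,5R)-5-(tert-butyldimethylsilyloxy)oct-1-en-1-yl]-1,2,3,4,4a,5,6,8a-octahydroquinolin-2-yl]methanol
Conditions: KOH, EtOH–H2O, reflux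
Reagents that add atoms: none
Why: Alkaline hydrolysis of the cyclic carbamate (acyl–oxygen cleavage, loss of carbonate) frees N1–H and the C9 alcohol; the ethers and alkenes are inert to hydroxide.

Step 18
Reactants: 26 amino alcohol
Product: 27 N-Boc derivative of 26
Conditions: Boc2O, MeOH, 40 °C
Reagents that add atoms: di-tert-butyl dicarbonate, CC(C)(C)OC(=O)OC(=O)OC(C)(C)C
Why: Carbamoylation of the more nucleophilic secondary amine with Boc2O, without an acylation catalyst, leaves the primary alcohol free.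

Step 19
Reactants: 27 N-Boc amino alcohol
Product: 29 tert-butyl (2R,3R,4aS,5R,8aR)-3-(benzyloxy)-5-[(1Z,5R)-5-(tert-butyldimethylsilyloxy)oct-1-en-1-yl]-2-methyl-3,4,4a,5,6,8a-hexahydroquinoline-1(2H)-carboxylate, via mesylate 28 (not isolated)
Conditions: MsCl, Et3N, CH2Cl2, −20 °C; crude 28, LiBHEt3, THF, 0 °C to rt
Reagents that add atoms: none
Why: Sulfonate formation and SN2 hydride displacement, the standard deoxygenation of N-Boc 2-(hydroxymethyl) azacycles, turns C9 into the C2 methyl group without touching C2; the crude mesylate is used at once so that it cannot close back to the oxazolidinone.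

Step 20
Reactants: 29 diene benzyl ether
Product: 30 tert-butyl (2R,3R,4aS,5S,8aR)-5-[(5R)-5-(tert-butyldimethylsilyloxy)octyl]-3-hydroxy-2-methyldecahydroquinoline-1-carboxylate
Conditions: H2 (3 atm), Pd(OH)2/C, EtOH, rt
Reagents that add atoms: none
Why: Heterogeneous catalytic hydrogenation saturates C7=C8 and C1′=C2′ and hydrogenolyses the benzyl ether in one operation, creating no new stereocentre and leaving O3 as the only free hydroxyl.

Step 21
Reactants: 30 C3 alcohol; 31 (2E,4E)-octa-2,4-dienoic acid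
Product: 33 N-Boc, O5′-TBS protected target, via mixed anhydride 32 (not isolated)
Conditions: 31, 2,4,6-Cl3C6H2COCl, Et3N, toluene, rt; then 30, DMAP, rt to 40 °C
Reagents that add atoms: none
Why: Yamaguchi esterification: DMAP attacks the mixed anhydride at the less hindered dienoyl carbonyl, and the acylpyridinium ion acylates the hindered C3 alcohol with retention at C3 and without moving the (E,E)-diene.

Step 22
Reactants: 33 protected ester
Product: 34 target, (2R,3R,4aS,5S,8aR)-5-[(5R)-5-hydroxyoctyl]-2-methyldecahydroquinolin-3-yl (2E,4E)-octa-2,4-dienoate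
Conditions: CF3CO2H–H2O (9:1), 0 °C to rt; cold aq NaHCO3
Reagents that add atoms: none
Why: Acidolysis removes Boc (tert-butyl cation, decarboxylation) and the silyl ether in one operation while the dienoate is stable to acid; cold, brief neutralisation limits O-to-N acyl shift.

Compound list
1 | tert-butyl (4R)-4-formyl-2,2-dimethyl-1,3-oxazolidine-3-carboxylate | O=C[C@H]1COC(C)(C)N1C(=O)OC(C)(C)C | starting material
2 | bis(isopinocampheyl)borinate of 3 | C=CC[C@@H](OB([C@H]1C[C@H]2C[C@@H]([C@@H]1C)C2(C)C)[C@H]1C[C@H]2C[C@@H]([C@@H]1C)C2(C)C)[C@H]1COC(C)(C)N1C(=O)OC(C)(C)C | intermediate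
3 | tert-butyl (4R)-4-[(1R)-1-hydroxybut-3-en-1-yl]-2,2-dimethyl-1,3-oxazolidine-3-carboxylate | C=CC[C@@H](O)[C@H]1COC(C)(C)N1C(=O)OC(C)(C)C | intermediate
4 | tert-butyl (4R)-4-[(1R)-1-(benzyloxy)but-3-en-1-yl]-2,2-dimethyl-1,3-oxazolidine-3-carboxylate | C=CC[C@@H](OCc1ccccc1)[C@H]1COC(C)(C)N1C(=O)OC(C)(C)C | intermediate
5 | secondary ozonide (1,2,4-trioxolane) of 4 | C1(C[C@@H](OCc2ccccc2)[C@H]2COC(C)(C)N2C(=O)OC(C)(C)C)OCOO1 | intermediate
6 | tert-butyl (4R)-4-[(1R)-1-(benzyloxy)-3-oxopropyl]-2,2-dimethyl-1,3-oxazolidine-3-carboxylate | O=CC[C@@H](OCc1ccccc1)[C@H]1COC(C)(C)N1C(=O)OC(C)(C)C | intermediate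
7 | tert-butyl (4R)-4-[(1R,3Z)-1-(benzyloxy)-5-methoxy-5-oxopent-3-en-1-yl]-2,2-dimethyl-1,3-oxazolidine-3-carboxylate | COC(=O)/C=C\C[C@@H](OCc1ccccc1)[C@H]1COC(C)(C)N1C(=O)OC(C)(C)C | intermediate
8 | methyl (2Z,5R,6R)-5-(benzyloxy)-6-[(tert-butoxycarbonyl)amino]-7-hydroxyhept-2-enoate | COC(=O)/C=C\C[C@@H](OCc1ccccc1)[C@@H](CO)NC(=O)OC(C)(C)C | intermediate
9 | methyl (2Z,5R,6R)-5-(benzyloxy)-6-[(tert-butoxycarbonyl)amino]-7-(methylsulfonyloxy)hept-2-enoate | COC(=O)/C=C\C[C@@H](OCc1ccccc1)[C@@H](COS(C)(=O)=O)NC(=O)OC(C)(C)C | intermediate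
10 | methyl (2Z,5R)-5-(benzyloxy)-5-[(4R)-2-oxo-1,3-oxazolidin-4-yl]pent-2-enoate | COC(=O)/C=C\C[C@@H](OCc1ccccc1)[C@H]1COC(=O)N1 | intermediate
11 | (E)-but-2-enal (crotonaldehyde) | C/C=C/C=O | starting material
12 | N-[(2E)-1-hydroxybut-2-enyl] hemiaminal of 10 | COC(=O)/C=C\C[C@@H](OCc1ccccc1)[C@H]1COC(=O)N1C(O)/C=C/C | intermediate
13 | methyl (2Z,5R)-5-(benzyloxy)-5-[(4R)-3-[(1E)-buta-1,3-dien-1-yl]-2-oxo-1,3-oxazolidin-4-yl]pent-2-enoate | COC(=O)/C=C\C[C@@H](OCc1ccccc1)[C@H]1COC(=O)N1/C=C/C=C | intermediate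
14 | methyl (2R,3R,4aS,5S,8aR)-3-(benzyloxy)-2-(hydroxymethyl)-1,2,3,4,4a,5,6,8a-octahydroquinoline-5-carboxylate N1,O-cyclic carbamate | c1ccccc1CO[C@@H]1C[C@H]2[C@@H](C(=O)OC)CC=C[C@H]2N3C(=O)OC[C@H]13 | intermediate
15 | C5-hydroxymethyl analogue of 14 | c1ccccc1CO[C@@H]1C[C@H]2[C@@H](CO)CC=C[C@H]2N3C(=O)OC[C@H]13 | intermediate
16 | C5-carbaldehyde analogue of 14 | c1ccccc1CO[C@@H]1C[C@H]2[C@@H](C=O)CC=C[C@H]2N3C(=O)OC[C@H]13 | intermediate
17 | (R)-2-propyloxirane | CCC[C@@H]1CO1 | starting material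
18 | (R)-hept-1-en-4-ol | CCC[C@H](CC=C)O | intermediate
19 | (R)-tert-butyl(hept-1-en-4-yloxy)dimethylsilane | CCC[C@H](CC=C)O[Si](C)(C)C(C)(C)C | intermediate
20 | 9-[(4R)-4-(tert-butyldimethylsilyloxy)heptyl]-9-borabicyclo[3.3.1]nonane | CCC[C@H](CCCB1C2CCCC1CCC2)O[Si](C)(C)C(C)(C)C | intermediate
21 | (R)-4-(tert-butyldimethylsilyloxy)heptan-1-ol | CCC[C@H](CCCO)O[Si](C)(C)C(C)(C)C | intermediate
22 | (R)-tert-butyl[(1-iodoheptan-4-yl)oxy]dimethylsilane | CCC[C@H](CCCI)O[Si](C)(C)C(C)(C)C | intermediate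
23 | [(4R)-4-(tert-butyldimethylsilyloxy)heptyl]triphenylphosphonium iodide | CCC[C@H](CCC[P+](c1ccccc1)(c1ccccc1)c1ccccc1)O[Si](C)(C)C(C)(C)C.[I-] | intermediate
24 | [(4R)-4-(tert-butyldimethylsilyloxy)heptylidene]triphenylphosphorane | CCC[C@H](CCC=P(c1ccccc1)(c1ccccc1)c1ccccc1)O[Si](C)(C)C(C)(C)C | intermediate
25 | Wittig product, oxazolidinone-fused octahydroquinoline with the (1Z,5R)-5-silyloxyoct-1-enyl chain on C5 | c1ccccc1CO[C@@H]1C[C@H]2[C@@H](/C=C\CC[C@H](O[Si](C)(C)C(C)(C)C)CCC)CC=C[C@H]2N3C(=O)OC[C@H]13 | intermediate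
26 | N1–H, C9–OH amino alcohol from 25 | c1ccccc1CO[C@@H]1C[C@H]2[C@@H](/C=C\CC[C@H](O[Si](C)(C)C(C)(C)C)CCC)CC=C[C@H]2N[C@@H]1CO | intermediate
27 | N-Boc amino alcohol | c1ccccc1CO[C@@H]1C[C@H]2[C@@H](/C=C\CC[C@H](O[Si](C)(C)C(C)(C)C)CCC)CC=C[C@H]2N(C(=O)OC(C)(C)C)[C@@H]1CO | intermediate
28 | C9 mesylate of 27 | c1ccccc1CO[C@@H]1C[C@H]2[C@@H](/C=C\CC[C@H](O[Si](C)(C)C(C)(C)C)CCC)CC=C[C@H]2N(C(=O)OC(C)(C)C)[C@@H]1COS(C)(=O)=O | intermediate
29 | N-Boc 2-methyl-3-benzyloxy octahydroquinoline with the octenyl chain | c1ccccc1CO[C@@H]1C[C@H]2[C@@H](/C=C\CC[C@H](O[Si](C)(C)C(C)(C)C)CCC)CC=C[C@H]2N(C(=O)OC(C)(C)C)[C@@H]1C | intermediate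
30 | tert-butyl (2R,3R,4aS,5S,8aR)-5-[(5R)-5-(tert-butyldimethylsilyloxy)octyl]-3-hydroxy-2-methyldecahydroquinoline-1-carboxylate | O[C@@H]1C[C@H]2[C@@H](CCCC[C@H](O[Si](C)(C)C(C)(C)C)CCC)CCC[C@H]2N(C(=O)OC(C)(C)C)[C@@H]1C | intermediate
31 | (2E,4E)-octa-2,4-dienoic acid | CCC/C=C/C=C/C(=O)O | starting material
32 | (2E,4E)-octa-2,4-dienoic 2,4,6-trichlorobenzoic anhydride | CCC/C=C/C=C/C(=O)OC(=O)c1c(Cl)cc(Cl)cc1Cl | intermediate
33 | N-Boc, O5′-TBS protected target | CCC/C=C/C=C/C(=O)O[C@@H]1C[C@H]2[C@@H](CCCC[C@H](O[Si](C)(C)C(C)(C)C)CCC)CCC[C@H]2N(C(=O)OC(C)(C)C)[C@@H]1C | intermediate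
34 | (2R,3R,4aS,5S,8aR)-5-[(5R)-5-hydroxyoctyl]-2-methyldecahydroquinolin-3-yl (2E,4E)-octa-2,4-dienoate | CCC/C=C/C=C/C(=O)O[C@@H]1C[C@H]2[C@@H](CCCC[C@H](O)CCC)CCC[C@H]2N[C@@H]1C | target

Total step count: 22. Longest linear sequence: 17 (steps 1–10 and 16–22).

Steps most likely to fail

**Step 8.** The cycloaddition may be slow, because the tether imposes the electronically mismatched orientation in which the donor-bearing C8a must bond to the β-carbon C4a. At the temperature then needed the (Z)-enoate can drift to (E), the diene can polymerise and exo closure can compete. The fallback changes the dienophile. Starting from 13, iBu2AlH (CH2Cl2, −78 °C) reduces the ester to the (Z)-allylic alcohol F1. MnO2 (CH2Cl2, rt) then oxidises it to the (Z)-enal F2. As a far stronger dienophile, F2 should cyclise at or below room temperature through the same chair, endo arrangement. This gives aldehyde 16 directly, where the route is rejoined and steps 9 and 10 are skipped.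

**Step 7.** Condensation at the hindered N–H may stall while crotonaldehyde self-condenses, and diene formed at 80 °C under acid may start to cyclise or hydrolyse. The fallback splits the event into two mild operations. Starting from 10, acetal exchange with (E)-1,1-diethoxybut-2-ene (camphorsulfonic acid cat., toluene, removal of EtOH) gives the N-(1-ethoxybut-2-enyl) N,O-acetal F3. Me3SiOTf and Et3N (CH2Cl2, 0 °C) then induce 1,4-elimination of ethanol, and the route is rejoined at 13.

**Step 1.** The reagent works against the anti preference of the aldehyde, so facial selectivity at C3 may erode. The fallback uses the substrate bias and then inverts. Starting from 1, CH2=CHCH2MgBr (THF, −78 °C) gives the Felkin–Anh anti alcohol F4. Mitsunobu inversion (4-nitrobenzoic acid, PPh3, diisopropyl azodicarboxylate) gives the (1R)-4-nitrobenzoate F5. K2CO3 in MeOH releases 3.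

Further compounds
F1 | step 8 | (4R)-4-[(1R,3Z)-1-(benzyloxy)-5-hydroxypent-3-en-1-yl]-3-[(1E)-buta-1,3-dien-1-yl]-1,3-oxazolidin-2-one | OC/C=C\C[C@@H](OCc1ccccc1)[C@H]1COC(=O)N1/C=C/C=C
F2 | step 8 | (2Z,5R)-5-(benzyloxy)-5-[(4R)-3-[(1E)-buta-1,3-dien-1-yl]-2-oxo-1,3-oxazolidin-4-yl]pent-2-enal | O=C/C=C\C[C@@H](OCc1ccccc1)[C@H]1COC(=O)N1/C=C/C=C
F3 | step 7 | methyl (2Z,5R)-5-(benzyloxy)-5-[(4R)-3-[(2E)-1-ethoxybut-2-en-1-yl]-2-oxo-1,3-oxazolidin-4-yl]pent-2-enoate | COC(=O)/C=C\C[C@@H](OCc1ccccc1)[C@H]1COC(=O)N1C(OCC)/C=C/C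
F4 | step 1 | tert-butyl (4R)-4-[(1S)-1-hydroxybut-3-en-1-yl]-2,2-dimethyl-1,3-oxazolidine-3-carboxylate | C=CC[C@H](O)[C@H]1COC(C)(C)N1C(=O)OC(C)(C)C
F5 | step 1 | tert-butyl (4R)-2,2-dimethyl-4-[(1R)-1-(4-nitrobenzoyloxy)but-3-en-1-yl]-1,3-oxazolidine-3-carboxylate | C=CC[C@@H](OC(=O)c1ccc(cc1)[N+](=O)[O-])[C@H]1COC(C)(C)N1C(=O)OC(C)(C)C
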